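**Retrosynthetic overview**
1. Target 24 ⇐ diol 20 by C15 oxidation, C16 methylenation and desilylation.
2. Diol 20 ⇐ dialdehyde 18 in one reductive operation: the C11 ketyl adds to C9 (ring C), then the C8 samarium enolate adds to the second aldehyde (ring D). The two CH2CHO arms are identical, so C13 is set in the same step as C8, C9 and C11.
3. Dialdehyde 18 ⇐ cyclopentene lactone 16 (ozonolysis) ⇐ spirolactone 10 + iodide 12 (alkylation, selenoxide elimination).
4. Spirolactone 10 ⇐ spiro-epoxide 7 + trifluoroethyl acrylate 8 (Ti(III) radical addition and lactonisation; sets C10).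
5. Epoxide 7 ⇐ enone ester 1 (asymmetric conjugate methylation / formaldehyde aldol sets C4 and C5). Ring order: A (bought) → lactone → C and D together.

Assumption: kaurane numbering is used throughout (the C4 CH2OH is C18, the C4 methyl is C19), TBS = tert-butyldimethylsilyl, and 1, 8 and 11 are bought.

Step 1
Reactants: 1 methyl 3-oxocyclohex-1-ene-1-carboxylate
Product: 4 methyl (1S,2S)-2-[(TBS-oxy)methyl]-1-methyl-3-oxocyclohexane-1-carboxylate, via methylzinc enolate 2 (not isolated), via zinc aldolate 3 (not isolated)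
Conditions: Me2Zn, Cu(OTf)2·C6H6 (2.5 mol %), chiral sulfonate-NHC–Ag complex (2.5 mol %, enantiomer giving 1S), t-BuOMe, −30 °C; then CH2O (monomer in THF), −78 °C; then TBSOTf, −78 → 0 °C
Reagents that add atoms: dimethylzinc C[Zn]C; formaldehyde C=O; tert-butyldimethylsilyl triflate CC(C)(C)[Si](C)(C)OS(=O)(=O)C(F)(F)F
Why: Cu–NHC-catalysed enantioselective conjugate addition of Me2Zn β to the ketone sets the quaternary C4, the zinc enolate then undergoes a kinetic aldol with formaldehyde anti to the pseudo-axial CO2Me (C6 trans to the ester, setting C5), and in-flask O-silylation of the zinc aldolate blocks retro-aldol and epimerisation.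

Step 2
Reactants: 4 methyl (1S,2S)-2-[(TBS-oxy)methyl]-1-methyl-3-oxocyclohexane-1-carboxylate
Product: 5 methyl (4S,5S)-4-[(TBS-oxy)methyl]-5-methyl-1-oxaspiro[2.5]octane-5-carboxylate (both epimers at the spiro carbon)
Conditions: Me3S+ I−, KHMDS, THF, −10 → 0 °C
Reagents that add atoms: trimethylsulfonium iodide C[S+](C)C.[I-]
Why: Corey–Chaykovsky epoxidation, in which the sulfonium methylide adds to the ketone much faster than to the hindered tertiary ester; the spiro configuration is irrelevant because step 5 erases it.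

Step 3
Reactants: 5 methyl (4S,5S)-4-[(TBS-oxy)methyl]-5-methyl-1-oxaspiro[2.5]octane-5-carboxylate
Product: 6 [(4S,5S)-4-[(TBS-oxy)methyl]-5-methyl-1-oxaspiro[2.5]octan-5-yl]methanol
Conditions: DIBAL-H (2.5 equiv), CH2Cl2, −78 °C; Rochelle salt
Reagents that add atoms: none
Why: DIBAL-H reduction of the ester to the primary alcohol at −78 °C, where the 2,2-disubstituted epoxide and the TBS ether are inert.

Step 4
Reactants: 6 [(4S,5S)-4-[(TBS-oxy)methyl]-5-methyl-1-oxaspiro[2.5]octan-5-yl]methanol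
Product: 7 (4S,5S)-4,5-bis[(TBS-oxy)methyl]-5-methyl-1-oxaspiro[2.5]octane
Conditions: TBSCl, imidazole, DMF, rt
Reagents that add atoms: tert-butyldimethylsilyl chloride CC(C)(C)[Si](C)(C)Cl
Why: Standard silylation of an unhindered primary alcohol under neutral conditions that leave the epoxide untouched.

Step 5
Reactants: 7 (4S,5S)-4,5-bis[(TBS-oxy)methyl]-5-methyl-1-oxaspiro[2.5]octane; 8 2,2,2-trifluoroethyl acrylate
Product: 10 (6R,7R,8S)-7,8-bis[(TBS-oxy)methyl]-8-methyl-2-oxaspiro[5.5]undecan-3-one, via titanium-bound hydroxy ester 9 (not isolated)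
Conditions: Cp2TiCl2 (20 mol %), Zn dust, 2,4,6-collidine·HCl, THF, rt
Reagents that add atoms: none
Why: Nugent–RajanBabu/Gansäuer Ti(III) reductive epoxide opening gives the tertiary C10 radical, whose Giese addition to the acrylate occurs equatorially (anti to the axial C4 methyl, so C9 ends trans to the C5 CH2OTBS and C10 is set), and after reduction and protonation the primary alkoxide lactonises on the activated trifluoroethyl ester.

Step 6
Reactants: 11 cyclopent-3-en-1-ylmethanol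
Product: 12 4-(iodomethyl)cyclopent-1-ene
Conditions: I2, PPh3, imidazole, CH2Cl2, 0 °C → rt
Reagents that add atoms: iodine II
Why: Appel-type iodination of a primary alcohol; the isolated alkene does not react with the phosphonium iodide at 0 °C.

Step 7
Reactants: 10 (6R,7R,8S)-7,8-bis[(TBS-oxy)methyl]-8-methyl-2-oxaspiro[5.5]undecan-3-one; 12 4-(iodomethyl)cyclopent-1-ene
Product: 13 (6R,7R,8S)-7,8-bis[(TBS-oxy)methyl]-4-(cyclopent-3-en-1-ylmethyl)-8-methyl-2-oxaspiro[5.5]undecan-3-one (epimers at C4 of the lactone)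
Conditions: LDA, THF, −78 °C; then 12, HMPA, −78 → −20 °C
Reagents that add atoms: none
Why: SN2 alkylation of the lactone lithium enolate with a primary iodide (HMPA offsets the β-branching); the new C8 centre is removed in step 8.

Step 8
Reactants: 13 (6R,7R,8S)-7,8-bis[(TBS-oxy)methyl]-4-(cyclopent-3-en-1-ylmethyl)-8-methyl-2-oxaspiro[5.5]undecan-3-one
Product: 16 (6R,7R,8S)-7,8-bis[(TBS-oxy)methyl]-4-(cyclopent-3-en-1-ylmethyl)-8-methyl-2-oxaspiro[5.5]undec-4-en-3-one, via selenide 14 (not isolated), via selenoxide 15 (not isolated)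
Conditions: LDA, THF, −78 °C; PhSeBr (1.05 equiv); then NaIO4, THF/MeOH/H2O, 0 °C → rt
Reagents that add atoms: none
Why: α-Selenenylation of the lactone enolate followed by selenoxide syn-elimination toward the ring CH2 (C9) gives the endocyclic C8=C9 enoate; periodate is used as oxidant so that the cyclopentene is not epoxidised.

Step 9
Reactants: 16 (6R,7R,8S)-7,8-bis[(TBS-oxy)methyl]-4-(cyclopent-3-en-1-ylmethyl)-8-methyl-2-oxaspiro[5.5]undec-4-en-3-one
Product: 18 3-{[(6R,7R,8S)-7,8-bis[(TBS-oxy)methyl]-8-methyl-3-oxo-2-oxaspiro[5.5]undec-4-en-4-yl]methyl}pentanedial, via ozonide 17 (not isolated)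
Conditions: O3, CH2Cl2, −78 °C (Sudan Red 7B end point); then PPh3, −78 °C → rt
Reagents that add atoms: ozone O=[O+][O-]
Why: Chemoselective ozonolysis, since the electron-rich cis-disubstituted cyclopentene reacts far faster than the electron-poor trisubstituted enoate; this unmasks the two identical CH2CHO arms on C13.

Step 10
Reactants: 18 3-{[(6R,7R,8S)-7,8-bis[(TBS-oxy)methyl]-8-methyl-3-oxo-2-oxaspiro[5.5]undec-4-en-4-yl]methyl}pentanedial
Product: 20 (4S,5R,8S,9S,10S,11R,13S)-6,18-bis(TBS-oxy)-11,15-dihydroxy-6,7-secokauran-7,20-olide (C15 epimers), via samarium enolate 19 (not isolated)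
Conditions: SmI2 (2.5 equiv, 0.1 M in THF, added over 1 h), t-BuOH (1 equiv), THF, −78 °C; aq NH4Cl
Reagents that add atoms: none
Why: Proposed new method: a desymmetrising SmI2 ketyl–olefin/aldol bicyclisation (closest known type: SmI2 aldehyde–unsaturated-lactone ketyl cyclisation with aldol trapping of the samarium enolate), in which one aldehyde forms a ketyl that adds 6-endo to C9 on the C1 face of the enoate (anti to C5) through a chair that keeps the other CH2CHO arm equatorial and the O–Sm over the enoate (sets C9, C11 and C13), a second electron gives the C8 samarium enolate, and this enolate adds to the remaining aldehyde on the face syn to H9 to close the bicyclo[3.2.1]octane (sets C8); slow addition of SmI2 keeps the mono-ketyl pathway ahead of pinacol coupling.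

Step 11
Reactants: 20 (4S,5R,8S,9S,10S,11R,13S)-6,18-bis(TBS-oxy)-11,15-dihydroxy-6,7-secokauran-7,20-olide
Product: 21 (4S,5R,8S,9S,10S,11R,13S)-6,18-bis(TBS-oxy)-11-hydroxy-15-oxo-6,7-secokauran-7,20-olide
Conditions: Dess–Martin periodinane (1.1 equiv), CH2Cl2, 0 °C
Reagents that add atoms: none
Why: Dess–Martin oxidation under reagent control, expected to take the cyclopentanol at C15 in preference to the C11 hydroxyl, which is shielded by C1H2 and C20H2 of the spiro ring A; both C15 epimers converge on the ketone.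

Step 12
Reactants: 21 (4S,5R,8S,9S,10S,11R,13S)-6,18-bis(TBS-oxy)-11-hydroxy-15-oxo-6,7-secokauran-7,20-olide
Product: 23 (4S,5R,8S,9S,10S,11R,13S)-6,18-bis(TBS-oxy)-11-hydroxy-15-oxo-6,7-secokaur-16-en-7,20-olide, via Mannich base 22 (not isolated)
Conditions: (CH2O)n, N-methylanilinium trifluoroacetate, THF, 65 °C
Reagents that add atoms: paraformaldehyde (as formaldehyde) C=O
Why: Gras α-methylenation (Mannich reaction then β-elimination of the amine), regiospecific because the C15 ketone can only enolise toward C16 (C8 is quaternary), under mildly acidic conditions that tolerate the free C11 hydroxyl, the lactone and the TBS ethers.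

Step 13
Reactants: 23 (4S,5R,8S,9S,10S,11R,13S)-6,18-bis(TBS-oxy)-11-hydroxy-15-oxo-6,7-secokaur-16-en-7,20-olide
Product: 24 (4S,5R,8S,9S,10S,11R,13S)-6,11,18-trihydroxy-15-oxo-6,7-secokaur-16-en-7,20-olide (CNP0152458.1)
Conditions: HF·pyridine, pyridine/THF, 0 °C → rt
Reagents that add atoms: none
Why: Fluoride-mediated cleavage of the two primary TBS ethers under buffered, non-basic conditions that leave the α-methylene ketone and the β-keto lactone intact.

**Compound list**
1 | methyl 3-oxocyclohex-1-ene-1-carboxylate | COC(=O)C1=CC(=O)CCC1 | starting material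
2 | methyl (1S)-1-methyl-3-[(methylzincio)oxy]cyclohex-2-ene-1-carboxylate (zinc enolate, not isolated) | C[Zn]OC1=C[C@@](C)(C(=O)OC)CCC1 | intermediate
3 | methyl (1S,2S)-1-methyl-2-{[(methylzincio)oxy]methyl}-3-oxocyclohexane-1-carboxylate (zinc aldolate, not isolated) | O=C1CCC[C@](C)(C(=O)OC)[C@H]1CO[Zn]C | intermediate
4 | methyl (1S,2S)-2-[(TBS-oxy)methyl]-1-methyl-3-oxocyclohexane-1-carboxylate | O=C1CCC[C@](C)(C(=O)OC)[C@H]1CO[Si](C)(C)C(C)(C)C | intermediate
5 | methyl (4S,5S)-4-[(TBS-oxy)methyl]-5-methyl-1-oxaspiro[2.5]octane-5-carboxylate (spiro carbon: both epimers) | C1OC12CCC[C@](C)(C(=O)OC)[C@H]2CO[Si](C)(C)C(C)(C)C | intermediate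
6 | [(4S,5S)-4-[(TBS-oxy)methyl]-5-methyl-1-oxaspiro[2.5]octan-5-yl]methanol | C1OC12CCC[C@](C)(CO)[C@H]2CO[Si](C)(C)C(C)(C)C | intermediate
7 | (4S,5S)-4,5-bis[(TBS-oxy)methyl]-5-methyl-1-oxaspiro[2.5]octane | C1OC12CCC[C@](C)(CO[Si](C)(C)C(C)(C)C)[C@H]2CO[Si](C)(C)C(C)(C)C | intermediate
8 | 2,2,2-trifluoroethyl acrylate | C=CC(=O)OCC(F)(F)F | starting material
9 | 2,2,2-trifluoroethyl 3-[(1R,2R,3S)-2,3-bis[(TBS-oxy)methyl]-1-(hydroxymethyl)-3-methylcyclohexyl]propanoate (present as its titanium alkoxide, not isolated) | OC[C@@]1(CCC(=O)OCC(F)(F)F)CCC[C@](C)(CO[Si](C)(C)C(C)(C)C)[C@H]1CO[Si](C)(C)C(C)(C)C | intermediate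
10 | (6R,7R,8S)-7,8-bis[(TBS-oxy)methyl]-8-methyl-2-oxaspiro[5.5]undecan-3-one | O=C1CC[C@]2(CO1)CCC[C@](C)(CO[Si](C)(C)C(C)(C)C)[C@H]2CO[Si](C)(C)C(C)(C)C | intermediate
11 | cyclopent-3-en-1-ylmethanol | OCC1CC=CC1 | starting material
12 | 4-(iodomethyl)cyclopent-1-ene | ICC1CC=CC1 | intermediate
13 | (6R,7R,8S)-7,8-bis[(TBS-oxy)methyl]-4-(cyclopent-3-en-1-ylmethyl)-8-methyl-2-oxaspiro[5.5]undecan-3-one (C4 of lactone: both epimers) | O=C1C(CC3CC=CC3)C[C@]2(CO1)CCC[C@](C)(CO[Si](C)(C)C(C)(C)C)[C@H]2CO[Si](C)(C)C(C)(C)C | intermediate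
14 | 4-(phenylselanyl) derivative of 13 (not isolated) | O=C1C([Se]c3ccccc3)(CC4CC=CC4)C[C@]2(CO1)CCC[C@](C)(CO[Si](C)(C)C(C)(C)C)[C@H]2CO[Si](C)(C)C(C)(C)C | intermediate
15 | selenoxide of 14 (not isolated) | O=C1C([Se](=O)c3ccccc3)(CC4CC=CC4)C[C@]2(CO1)CCC[C@](C)(CO[Si](C)(C)C(C)(C)C)[C@H]2CO[Si](C)(C)C(C)(C)C | intermediate
16 | (6R,7R,8S)-7,8-bis[(TBS-oxy)methyl]-4-(cyclopent-3-en-1-ylmethyl)-8-methyl-2-oxaspiro[5.5]undec-4-en-3-one | O=C1C(CC3CC=CC3)=C[C@]2(CO1)CCC[C@](C)(CO[Si](C)(C)C(C)(C)C)[C@H]2CO[Si](C)(C)C(C)(C)C | intermediate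
17 | secondary ozonide (6,7,8-trioxabicyclo[3.2.1]octan-3-ylmethyl group) of 16 (not isolated) | O=C1C(CC3CC4OOC(C3)O4)=C[C@]2(CO1)CCC[C@](C)(CO[Si](C)(C)C(C)(C)C)[C@H]2CO[Si](C)(C)C(C)(C)C | intermediate
18 | 3-{[(6R,7R,8S)-7,8-bis[(TBS-oxy)methyl]-8-methyl-3-oxo-2-oxaspiro[5.5]undec-4-en-4-yl]methyl}pentanedial | O=C1C(CC(CC=O)CC=O)=C[C@]2(CO1)CCC[C@](C)(CO[Si](C)(C)C(C)(C)C)[C@H]2CO[Si](C)(C)C(C)(C)C | intermediate
19 | samarium enolate after the first ring closure: ring C formed, C11–OSmI2, C8=C7(OSmI2) ketene acetal, C13 carries CH2CHO (not isolated) | O=CC[C@@H]1C[C@@H](O[Sm](I)I)[C@@H]2C(C1)=C(O[Sm](I)I)OC[C@]23CCC[C@](C)(CO[Si](C)(C)C(C)(C)C)[C@H]3CO[Si](C)(C)C(C)(C)C | intermediate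
20 | (4S,5R,8S,9S,10S,11R,13S)-6,18-bis(TBS-oxy)-11,15-dihydroxy-6,7-secokauran-7,20-olide (C15: both epimers) | C1C(O)[C@]23C[C@H]1C[C@@H](O)[C@H]2[C@@]1(CCC[C@](C)(CO[Si](C)(C)C(C)(C)C)[C@H]1CO[Si](C)(C)C(C)(C)C)COC3=O | intermediate
21 | (4S,5R,8S,9S,10S,11R,13S)-6,18-bis(TBS-oxy)-11-hydroxy-15-oxo-6,7-secokauran-7,20-olide | C1C(=O)[C@]23C[C@H]1C[C@@H](O)[C@H]2[C@@]1(CCC[C@](C)(CO[Si](C)(C)C(C)(C)C)[C@H]1CO[Si](C)(C)C(C)(C)C)COC3=O | intermediate
22 | 16-[(N-methylanilino)methyl] derivative of 21 (Mannich base, C16 unassigned, not isolated) | CN(c1ccccc1)CC1C(=O)[C@]23C[C@H]1C[C@@H](O)[C@H]2[C@@]1(CCC[C@](C)(CO[Si](C)(C)C(C)(C)C)[C@H]1CO[Si](C)(C)C(C)(C)C)COC3=O | intermediate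
23 | (4S,5R,8S,9S,10S,11R,13S)-6,18-bis(TBS-oxy)-11-hydroxy-15-oxo-6,7-secokaur-16-en-7,20-olide | C=C1C(=O)[C@]23C[C@H]1C[C@@H](O)[C@H]2[C@@]1(CCC[C@](C)(CO[Si](C)(C)C(C)(C)C)[C@H]1CO[Si](C)(C)C(C)(C)C)COC3=O | intermediate
24 | (4S,5R,8S,9S,10S,11R,13S)-6,11,18-trihydroxy-15-oxo-6,7-secokaur-16-en-7,20-olide (CNP0152458.1) | C=C1C(=O)[C@]23C[C@H]1C[C@@H](O)[C@H]2[C@@]1(CCC[C@](C)(CO)[C@H]1CO)COC3=O | target

**Step count and risks**
Total steps: 13. Longest linear sequence: 12 (steps 1–5 and 7–13; step 6 is the side branch).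

The three steps most likely to fail:

Step 10. The 1,5-dialdehyde can undergo pinacol coupling, the enolate can be protonated before the aldol, and the choice between the two arms may be imperfect. The fallback sets out from 16 and differentiates the two chain ends before the reduction. Ozonolysis in CH2Cl2/MeOH with NaHCO3 gives the aldehyde/α-methoxy hydroperoxide F1, which Ac2O/Et3N dehydrates to the aldehyde methyl ester F2 (both C13 epimers). SmI2 in THF without a proton source then gives the ring-C samarium enolate F3, which closes ring D by Claisen-type acylation on its CO2Me arm and rejoins the route at 21. Only the C13 epimer with the ester arm on the H9 side can close, so at most half the material is productive, but no pinacol is possible and step 11 is bypassed.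

Step 11. The Dess–Martin reagent may not discriminate between the C15 and C11 hydroxyls. The fallback sets out from 20 and replaces reagent control by a temporary protecting group. TESOTf/2,6-lutidine at −78 °C gives the 11-O-triethylsilyl ether F4, excess Dess–Martin periodinane oxidises C15 to give the 11-O-triethylsilyl 15-ketone F5, and PPTS/MeOH removes the secondary TES group (primary TBS ethers survive) to rejoin at 21.

Step 1. The one-flask formaldehyde trapping and silylation may give poor yield or poor C5 selectivity. The fallback sets out from 1: the same conjugate methylation is quenched with TMSCl to isolate the regiodefined trimethylsilyl enol ether F6. A Lewis-acid Mukaiyama hydroxymethylation (aqueous CH2O, Yb(OTf)3, THF) then gives the hydroxy ketone F7, whose C5 epimers can be separated before TBSCl/imidazole delivers 4.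

**Further compounds**
F1 | step 10 | aldehyde/α-methoxy hydroperoxide from methanolic ozonolysis of 16 (C13 and acetal carbon unassigned) | O=C1C(CC(CC=O)CC(OC)OO)=C[C@]2(CO1)CCC[C@](C)(CO[Si](C)(C)C(C)(C)C)[C@H]2CO[Si](C)(C)C(C)(C)C
F2 | step 10 | methyl 3-{[(6R,7R,8S)-7,8-bis[(TBS-oxy)methyl]-8-methyl-3-oxo-2-oxaspiro[5.5]undec-4-en-4-yl]methyl}-5-oxopentanoate (both C13 epimers) | O=C1C(CC(CC=O)CC(=O)OC)=C[C@]2(CO1)CCC[C@](C)(CO[Si](C)(C)C(C)(C)C)[C@H]2CO[Si](C)(C)C(C)(C)C
F3 | step 10 | ring-C samarium enolate carrying the CH2CO2Me arm on C13 | COC(=O)C[C@@H]1C[C@@H](O[Sm](I)I)[C@@H]2C(C1)=C(O[Sm](I)I)OC[C@]23CCC[C@](C)(CO[Si](C)(C)C(C)(C)C)[C@H]3CO[Si](C)(C)C(C)(C)C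
F4 | step 11 | 11-O-triethylsilyl ether of 20 | C1C(O)[C@]23C[C@H]1C[C@@H](O[Si](CC)(CC)CC)[C@H]2[C@@]1(CCC[C@](C)(CO[Si](C)(C)C(C)(C)C)[C@H]1CO[Si](C)(C)C(C)(C)C)COC3=O
F5 | step 11 | 11-O-triethylsilyl ether of 21 | C1C(=O)[C@]23C[C@H]1C[C@@H](O[Si](CC)(CC)CC)[C@H]2[C@@]1(CCC[C@](C)(CO[Si](C)(C)C(C)(C)C)[C@H]1CO[Si](C)(C)C(C)(C)C)COC3=O
F6 | step 1 | methyl (1S)-1-methyl-3-(trimethylsilyloxy)cyclohex-2-ene-1-carboxylate | C[Si](C)(C)OC1=C[C@@](C)(C(=O)OC)CCC1
F7 | step 1 | methyl (1S,2S)-2-(hydroxymethyl)-1-methyl-3-oxocyclohexane-1-carboxylate | O=C1CCC[C@](C)(C(=O)OC)[C@H]1CO
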